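The target: follow it through these flasks, which share one charge of nucleophile and free base and differ in the electrophile charged, since the target is made from electrophile and nucleophile and then decays by itself to the over-reaction product.

| flask | electrophile | nucleophile | free base | time |
|---|---|---|---|---|
| winter | 0.0060 M | 0.0525 M | 0.0550 M | 40 h |
| summer | 0.015 M | 0.0525 M | 0.0550 M | 40 h |
| midnight | 0.050 M | 0.0525 M | 0.0550 M | 40 h |
| noon | 0.15 M | 0.0525 M | 0.0550 M | 40 h |
| autumn | 0.50 M | 0.0525 M | 0.0550 M | 40 h |

    nucleophile + acid set free ⇌ protonated nucleophile, settled at all times (K1 = 2090 /M)
    target → over-reaction product (k2 = 9.51 × 10⁻⁴ /min)
    electrophile + nucleophile → acid set free + target (k3 = 0.296 /M/min)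
    acid set free + free base ⇌ salt of the base (K4 = 33000 /M, k4 = 0.0644 /M/min)

- amount of target at the end, in percent of the electrophile charged for winter, summer, midnight, noon, autumn, in this order
- the course of these numbers from the first flask to the last (rises all the way / falls, then rises / rises, then falls / falls all the way / hardly changes)

- "hardly changes" means that all values lie within two and a half points (for a concentration: within two and a half percent of the largest)
- run time (winter): 40 h

Ask first how the target's life compares with its making. Its half-life is 12.1 h, while in the winter flask the electrophile as charged has a half-life of 0.74 h by the making step, so treat the winter target as born at the start. Take as the zero of the scale 10.2%, the survival factor, the fraction of a target born at the start that still stands at the end, and read a flask above it as one that made its target later.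

Ask next what can delay the making. In the winter flask the acid set free sits on the nucleophile, with a binding measure of 110, and the free base, by its forward step alone, takes the acid with a half-life of 3.3 h, slower than the making, so count two nucleophiles per electrophile early on. That covers 438% of the electrophile in the winter flask but 52.5% in the midnight flask, whose remainder waits for the free base; spread that remainder evenly over the run, where a target keeps on average 39.3%, and the midnight flask comes to 24.0%, a rough figure that counts the whole remainder as made.

Ask last what the charge allows: in the autumn flask the nucleophile is 10.5% of the electrophile, one nucleophile per target, so with the midnight figure above the zero and the autumn flask below it I commit to the course rises, then falls.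

The forecast gives 11%, 11.4%, 15%, 5.8% and 1.3%, with the course rises, then falls, on the ground that “the slow free base releases it late, so fresher target survives and the yield peaks”; its first value stands above my zero and its third below my midnight figure.

The flasks give 11.0%, 11.2%, 15.1%, 5.58% and 1.25%, with the course rises, then falls.

In the winter flask half of the making is done by 0.795 h, far less than a target half-life of 12 h, and at 0.795 h target is made 14.9 times as fast as it is used up, each step taken net; moving the birth to that half-way time lifts the survival factor to 10.7%, beside the 11.0% found. In the autumn flask, the nucleophile's share of the electrophile times the survival factor gives 1.07%, beside the 1.25% found.

(The rate constants were chosen freely, and the outcome is calculated.)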